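How much target can this flask hold at its best, and when? That is the question, and the thing to watch is the race between making and losing target.

| flask | substrate | reagent | precatalyst | remark | time |
|---|---|---|---|---|---|
| Monday's | 0.25 M | 0.70 equiv | 0.067 mol% | run made earlier |  |
| Tuesday's | 0.25 M | 0.70 equiv | 0.15 mol% | run made earlier |  |
| Thursday's | 0.25 M | 1.4 equiv | 0.1 mol% | run made earlier |  |
| flask | 0.25 M | 0.700 equiv | 0.1 mol% |  | 20 min |

| run | time / min | target / % | substrate / % |
|---|---|---|---|
| Monday's | 0.667 | 6.9 | 92.9 |
| Monday's | 1.33 | 20.2 | 78.5 |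
| Monday's | 3.00 | 43.3 | 45.0 |
| Monday's | 6.00 | 32.1 | 30.1 |
| Monday's | 12.0 | 15.8 | 30.0 |
| Tuesday's | 0.667 | 15.3 | 85.1 |
| Tuesday's | 1.33 | 38.6 | 58.0 |
| Tuesday's | 3.00 | 45.8 | 30.5 |
| Tuesday's | 6.00 | 26.2 | 30.3 |
| Tuesday's | 12.0 | 14.3 | 29.5 |
| Thursday's | 0.667 | 10.9 | 88.6 |
| Thursday's | 1.33 | 32.0 | 65.5 |
| Thursday's | 3.00 | 59.0 | 15.7 |
| Thursday's | 6.00 | 36.8 | 0 |
| Thursday's | 12.0 | 17.1 | 0 |

(each reading ± 0.3 percentage points)

- the moment within 20 min at which there is most target
- the amount of target, in percent of the substrate charged, at that time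

- the numbers in the tables scatter by 0.3 percentage points (one standard deviation)

Substrate stops at 30.0 % on Monday but reaches 0 % on Thursday with more reagent, so reagent is the limiting reagent and this flask's ceiling is 70.0 % of the substrate. While it lasts, substrate falls by 0.201 min⁻¹ of the charge on Monday and 0.409 min⁻¹ on Tuesday, so by linear interpolation in loading we take 0.283 min⁻¹ here. Late on Monday, with substrate still, 1/[target] rises by 0.536 min⁻¹, target counted as a fraction of the charge, and we take this as our loss constant, reckoning the loss as [target] squared.

Now turn the question round: what would bring the top before the reagent ends? Loss must catch making. The loss ratio, the loss at the ceiling divided by the full rate of making, is 0.926, and the even race stands at one. This flask lies just below it, so at full making the top comes with the end of the reagent.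

The forecast says 2.8 min and 54 %, because “formation still exceeds loss until then”.

The flask gives 48.5 % at 2.76 min.

    catalyst intermediate D ⇌ free catalyst + target (K = 0.160 M, k = 58.0 s⁻¹)
    target + released group → side product (k = 0.0350 M⁻¹ s⁻¹)
    substrate + catalyst intermediate B ⇌ catalyst intermediate C (K = 35.0 M⁻¹, k = 120 M⁻¹ s⁻¹)
    catalyst intermediate A → released group + catalyst intermediate B (k = 60.0 s⁻¹)
    precatalyst → free catalyst (k = 0.0160 s⁻¹)
    reagent + free catalyst → catalyst intermediate A (k = 370 M⁻¹ s⁻¹)
    catalyst intermediate C ⇌ catalyst intermediate D (K = 12.0, k = 81.0 s⁻¹)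

The time agrees, but the height is lower than forecast. At a top, making equals loss, so our loss constant puts making there at 0.126 min⁻¹, below the 0.283 min⁻¹ we assumed, with reagent still at 9.22 % of its charge. This flask, at loss ratio 0.926, kept 0.693 of its ceiling. With 0.25 mol% of precatalyst, extrapolated making of 0.660 min⁻¹ gives a loss ratio of 0.398, lower, and that neighbour kept 0.787, a top of 55.1 %.

Readings and results come from a simulation for an exercise, and the scatter is random.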